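Cuts: first the ester C–O bond between the acyl carbonyl C1 and the primary oxygen of the 2-(4-hydroxyphenyl)ethyl unit, then the C11–C12 CH2–CH2 bond inside the C32 acyl chain.
Enabling feature: C2 to C32 are thirty CH2 groups and one CH3 in a straight line on the single carbonyl C1, with no branches, heteroatoms or double bonds. The only ring, the phenol benzene ring, lies beyond the ester oxygen and can be attached later, so every CH2–CH2 bond is open to radical-radical coupling, and C11–C12 is the one that falls between two bulk acids.
Forward: dodecanedioic acid 1 goes through its dimethyl ester 2 and the potassium salt 3 to the half ester 4 (C1–C11 plus a carboxyl that is lost). Then 4 and docosanoic acid 5 (C12–C32 plus a carboxyl that is lost) are joined at C11–C12, by way of the primary radicals 6 and 7, in a mixed Kolbe electrolysis that gives methyl dotriacontanoate 8.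
Saponification (potassium soap 9) gives dotriacontanoic acid 10, whose carbonyl is then joined by a lipase to the primary oxygen of unprotected tyrosol 11 to give basalethanolide A 12. No ring is formed anywhere; the benzene ring is bought.
Stereochemistry: the molecule contains neither a stereocentre nor a configured double bond, so the route has no stereochemical task.

Key step: step 3

Remark on the chemistry: the acyl chain of the target SMILES is read as 32 carbons (dotriacontanoyl), numbered from the ester carbonyl (C1) to the terminal methyl (C32).

Step 1
Reactants: 1 dodecanedioic acid
Product: 2 dimethyl dodecanedioate
Conditions: MeOH (solvent), H2SO4 (cat.), reflux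
Reagents that add atoms: methanol, CO
Why: Fischer esterification: with methanol as solvent the acid-catalysed equilibrium should be driven to the diester at both identical carboxyl groups, and the saturated chain offers nothing else to react.

Step 2
Reactants: 2 dimethyl dodecanedioate
Product: 4 methyl hydrogen dodecanedioate, via potassium 12-methoxy-12-oxododecanoate 3 (not isolated)
Conditions: KOH (1.0 equiv), MeOH, rt; then aq HCl (pH 2)
Reagents that add atoms: potassium hydroxide, [K+].[OH-]
Why: Partial saponification (BAc2 ester hydrolysis) with exactly one equivalent of hydroxide: the two ester groups are equivalent and too far apart to sense each other, so the outcome is statistical, but salt 3 stays in water while unchanged 2 is extracted and recycled, any diacid 1 (left undissolved when 4 is taken up in warm heptane–toluene) returns to step 1, and methanol as solvent makes alkoxide exchange degenerate.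

Step 3
Reactants: 4 methyl hydrogen dodecanedioate; 5 docosanoic acid
Product: 8 methyl dotriacontanoate, via 10-(methoxycarbonyl)decyl radical 6 (not isolated), via henicosyl radical 7 (not isolated)
Conditions: Pt foil anode and Pt foil cathode, undivided cell; 4 (4 equiv), 5 (1 equiv), NaOMe (5 mol % of total acid), MeOH–cyclohexane (4:1), 50–55 °C, constant current (about 0.3 A/cm2), polarity reversed at intervals, until the electrolyte turns faintly alkaline
Reagents that add atoms: none
Why: Mixed (crossed) Kolbe electrolysis: the carboxylates of 4 and 5, held as a dense layer on the platinum anode, each give up one electron, and the acyloxy radicals lose CO2 at once to leave the primary radicals 6 and 7, which combine at the electrode surface to form the C11–C12 CH2–CH2 bond of 8, while the carboxyl protons are reduced to H2 at the cathode and so keep the small pool of carboxylate base alive. The closest known reaction type is the anodic chain extension of a long-chain fatty acid with the half ester of an alkanedioic acid, a classical route to very long fatty esters. The step closes no ring and creates no stereocentre. Two selectivities are needed: radical coupling rather than a second oxidation to the cation (Hofer-Moest ethers and alkenes), and cross- rather than homo-coupling. The first is secured by the substrates themselves, since both acids carry an unsubstituted alpha-CH2 and give primary radicals that are hard to oxidise, helped by smooth platinum, high current density and an only partly neutralised electrolyte; the ester of 4 lies ten CH2 groups from the reacting carboxyl, is inert at the anode and can only exchange methoxy for methoxy with the solvent. The second is merely statistical, so 4 is used in excess to send most of radical 7 into 8, and the three coupling products carry zero, one and two ester groups (dotetracontane, 8 and dimethyl docosanedioate), which should make separation on silica or by crystallisation straightforward.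

Step 4
Reactants: 8 methyl dotriacontanoate
Product: 10 dotriacontanoic acid, via potassium dotriacontanoate 9 (not isolated)
Conditions: KOH (5 equiv), EtOH–THF–H2O, reflux; then aq HCl, 60 °C
Reagents that add atoms: potassium hydroxide, [K+].[OH-]
Why: Saponification (BAc2) followed by acidification: the methyl ester is the only electrophilic site of 8, and the THF cosolvent at reflux should keep the waxy ester and its soap 9 in solution long enough for complete hydrolysis.

Step 5
Reactants: 10 dotriacontanoic acid; 11 tyrosol, 4-(2-hydroxyethyl)phenol
Product: 12 basalethanolide A, 2-(4-hydroxyphenyl)ethyl dotriacontanoate
Conditions: immobilised Candida antarctica lipase B (acrylic resin), 11 (2 equiv), 4 Å molecular sieves, toluene–2-methyl-2-butanol (4:1), 65 °C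
Reagents that add atoms: none
Why: Lipase-catalysed esterification, well known for tyrosol and fatty acids: the serine hydrolase is acylated by 10 and passes the acyl group only to the unhindered primary aliphatic hydroxyl of 11, the phenolic hydroxyl being no competent acceptor in the active site, while the sieves take up the water and the tertiary alcohol cosolvent, itself not acylated, keeps 11 dissolved.

Compound list
1 | dodecanedioic acid | OC(=O)CCCCCCCCCCC(=O)O | starting material
2 | dimethyl dodecanedioate | COC(=O)CCCCCCCCCCC(=O)OC | intermediate
3 | potassium 12-methoxy-12-oxododecanoate | COC(=O)CCCCCCCCCCC(=O)[O-].[K+] | intermediate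
4 | methyl hydrogen dodecanedioate (12-methoxy-12-oxododecanoic acid) | COC(=O)CCCCCCCCCCC(=O)O | intermediate
5 | docosanoic acid (behenic acid) | CCCCCCCCCCCCCCCCCCCCCC(=O)O | starting material
6 | 10-(methoxycarbonyl)decyl radical | [CH2]CCCCCCCCCC(=O)OC | intermediate
7 | henicosyl radical | [CH2]CCCCCCCCCCCCCCCCCCCC | intermediate
8 | methyl dotriacontanoate | CCCCCCCCCCCCCCCCCCCCCCCCCCCCCCCC(=O)OC | intermediate
9 | potassium dotriacontanoate | CCCCCCCCCCCCCCCCCCCCCCCCCCCCCCCC(=O)[O-].[K+] | intermediate
10 | dotriacontanoic acid | CCCCCCCCCCCCCCCCCCCCCCCCCCCCCCCC(=O)O | intermediate
11 | tyrosol, 4-(2-hydroxyethyl)phenol | OCCc1ccc(O)cc1 | starting material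
12 | basalethanolide A, 2-(4-hydroxyphenyl)ethyl dotriacontanoate | CCCCCCCCCCCCCCCCCCCCCCCCCCCCCCCC(=O)OCCc1ccc(O)cc1 | target

Total step count: 5
Longest linear sequence: 5 steps (1, 2, 4, 8, 10, 12). Acid 5 enters at step 3 and tyrosol 11 at step 5.

Steps most likely to fail

Step 3. The anode may foul as the waxy products and the sparingly soluble acid 5 deposit on it. That thins the carboxylate layer and lets solvent oxidation and over-oxidation to cations take over. Homo-coupling and disproportionation also drain the henicosyl radical. The fallback keeps the carboxyl of 5 as the radical source but pairs it with a defined nucleophile instead of a second radical. Setting out from 5, condensation with N-hydroxyphthalimide (N,N'-diisopropylcarbodiimide, DMAP cat., warm CH2Cl2–THF) should give the redox-active ester 1,3-dioxoisoindolin-2-yl docosanoate F1. Bought methyl 11-bromoundecanoate is converted with Zn dust and LiCl in THF at 50 °C into (11-methoxy-11-oxoundecyl)zinc bromide F2. Nickel-catalysed decarboxylative Negishi-type alkyl-alkyl coupling of F1 with an excess of F2 (NiCl2(dme), 4,4'-di-tert-butyl-2,2'-bipyridine, THF–DMF, rt) forms the same C11–C12 bond without a statistical partner and comes back to the route at 8.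

Step 5. The acyl transfer may stall, because the C32 acid dissolves poorly at temperatures the enzyme tolerates and its very long chain may enter the acyl pocket only slowly. The fallback replaces enzymatic chemoselectivity by a protecting group. Setting out from 11, alkylation of the phenoxide alone (BnBr, K2CO3, acetone, reflux) should give 2-[4-(benzyloxy)phenyl]ethanol F3. Steglich esterification of 10 with F3 (N,N'-diisopropylcarbodiimide, DMAP, toluene–CH2Cl2, 40 °C) gives 2-[4-(benzyloxy)phenyl]ethyl dotriacontanoate F4. Hydrogenolysis (H2, Pd/C, THF–EtOAc, 40 °C) removes the benzyl ether, leaves the homobenzylic ester C–O bond untouched, and comes back to the route at 12.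

Step 2. Hydrolysis may run on past the half-ester stage, and the potassium soaps may emulsify during the extractive separation. The fallback exchanges kinetic partial hydrolysis for a base-free thermodynamic redistribution. Setting out from equimolar 1 and 2, heating with a little methanol and concentrated HCl (cat.) in di-n-butyl ether should level the mixture by acid-catalysed ester interchange toward the half ester. This is separated by fractional distillation in vacuo, with 1 and 2 returned to the next batch, and the sequence comes back to the route at 4. No compound outside the list is made (entry F0).

Further compounds
F1 | step 3 | 1,3-dioxoisoindolin-2-yl docosanoate | CCCCCCCCCCCCCCCCCCCCCC(=O)ON1C(=O)c2ccccc2C1=O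
F2 | step 3 | (11-methoxy-11-oxoundecyl)zinc bromide | COC(=O)CCCCCCCCCC[Zn]Br
F3 | step 5 | 2-[4-(benzyloxy)phenyl]ethanol | OCCc1ccc(OCc2ccccc2)cc1
F4 | step 5 | 2-[4-(benzyloxy)phenyl]ethyl dotriacontanoate | CCCCCCCCCCCCCCCCCCCCCCCCCCCCCCCC(=O)OCCc1ccc(OCc2ccccc2)cc1
F0 | step 2 | none | none
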